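A direct plan would build the furan on a preformed ring A: iodinated, differentially protected benzaldehyde A1 would be condensed to chalcone A2, an oxidative 1,2-aryl shift and cyclisation would give iodobenzofuran carbaldehyde A3, and Sonogashira coupling to A4 followed by hydrogenation would finish.
Its weakest steps would be:
- the differentiation of the three ring A oxygens and the iodination between them, protecting-group steps that would add length, with site selectivity resting on chelation alone;
- the aryl migration, in which a very electron-rich, iodinated ring would have to migrate before it is oxidised;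
- the last hydrogenation, which would have to cleave benzyl ethers without reducing the formyl group.

The strategy builds ring A (the benzene ring, C4–C7) last, on a preformed 2-aryl-3-(masked formyl)furan. Ring A is cut into a furan-2-yl diazomethyl ketone, which supplies C4 and C7, and a 1-methoxyalkyne, which supplies C5 and C6 with the saturated side chain in place; C4(OH)–C5(alkyl)–C6(OMe)–C7(H) is exactly the pattern that a ketene/ynol ether benzannulation writes. One cascade (Wolff rearrangement, [2+2] cycloaddition, 4π opening, 6π electrocyclisation onto furan C3, tautomerisation) forms four ring A bonds (C7–C7a, C6–C7, C4–C5, C3a–C4) with 4-OH and 6-OMe already told apart. Hence no ring A oxygen is differentiated, nothing is iodinated or cross-coupled there, no aryl group migrates, and no hydrogenation meets the formyl group.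

Key step: step 8

Assumption: the target is achiral, so no stereocentre has to be set; benzofuran numbering is O1, C2 (aryl), C3 (CHO), C3a, C4 (OH), C5 (chain), C6 (OMe), C7, C7a, and compounds 1, 3, 6 and 8 are taken as commercial.

Step 1
Reactants: 1 4-bromo-2-methylbutan-2-ol
Product: 2 [(4-bromo-2-methylbutan-2-yl)oxy]triethylsilane
Conditions: Et3SiOSO2CF3 (1.2 equiv), 2,6-lutidine (1.5 equiv), CH2Cl2, −78 to 0 °C
Reagents that add atoms: triethylsilyl trifluoromethanesulfonate, CC[Si](CC)(CC)OS(=O)(=O)C(F)(F)F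
Why: O-silylation of a hindered tertiary alcohol with a silyl triflate and a hindered pyridine base, which leaves the primary bromide untouched and forms no stereocentre.

Step 2
Reactants: 3 2-chloro-1,1-dimethoxyethane; 2 [(4-bromo-2-methylbutan-2-yl)oxy]triethylsilane
Product: 5 triethyl[(6-methoxy-2-methylhex-5-yn-2-yl)oxy]silane, via sodium methoxyacetylide 4 (not isolated)
Conditions: 3 (1.25 equiv), NaNH2 (3.75 equiv), NH3(l), −33 °C; then 2 (1.0 equiv) in THF, −33 °C to rt; purification on Et3N-deactivated silica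
Reagents that add atoms: none
Why: Two β-eliminations (MeOH, HCl) and a deprotonation by NaNH2 turn the chloroacetal into sodium methoxyacetylide 4, which is alkylated in an SN2 reaction by the unhindered primary bromide, the standard preparation of 1-alkoxy-1-alkynes from chloroacetaldehyde acetals; the hindered tertiary silyl ether should survive the amide base.

Step 3
Reactants: 6 4-bromo-3-methoxyphenol
Product: 7 (4-bromo-3-methoxyphenoxy)tri(propan-2-yl)silane
Conditions: iPr3SiCl (1.1 equiv), imidazole (2 equiv), DMF, rt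
Reagents that add atoms: chlorotri(propan-2-yl)silane, CC(C)[Si](Cl)(C(C)C)C(C)C
Why: Standard silylation of a phenol with a silyl chloride and imidazole; the bulky silyl ether withstands the organometallic steps and shields the arene C–H between the two oxygens from later lithiation.

Step 4
Reactants: 8 furan-3-carbaldehyde
Product: 9 2-(furan-3-yl)-1,3-dioxolane
Conditions: HOCH2CH2OH (3 equiv), TsOH·H2O (2 mol %), toluene, reflux, Dean–Stark trap
Reagents that add atoms: ethane-1,2-diol, OCCO
Why: Acid-catalysed acetalisation with azeotropic removal of water, which masks the formyl group as a base-stable dioxolane that also directs the following metalation.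

Step 5
Reactants: 9 2-(furan-3-yl)-1,3-dioxolane; 7 (4-bromo-3-methoxyphenoxy)tri(propan-2-yl)silane
Product: 12 {4-[3-(1,3-dioxolan-2-yl)furan-2-yl]-3-methoxyphenoxy}tri(propan-2-yl)silane, via 2-furyllithium 10 (not isolated), via 2-furylzinc chloride 11 (not isolated)
Conditions: 9 (1.2 equiv), n-BuLi (1.2 equiv), THF, −78 to −20 °C; ZnCl2 (1.3 equiv), −20 °C to rt; 7 (1.0 equiv), Pd(OAc)2 (2 mol %), SPhos (4 mol %), 60 °C
Reagents that add atoms: none
Why: Directed α-lithiation of a 3-(dialkoxymethyl)furan goes to C2, the α-position next to the coordinating acetal, transmetalation to zinc gives 11, and Negishi coupling with the electron-rich aryl bromide under a zerovalent palladium catalyst formed from Pd(OAc)2 and the dialkylbiarylphosphine joins furan C2 to the aryl ring without forming a stereocentre.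

Step 6
Reactants: 12 {4-[3-(1,3-dioxolan-2-yl)furan-2-yl]-3-methoxyphenoxy}tri(propan-2-yl)silane
Product: 14 1-[4-(1,3-dioxolan-2-yl)-5-{2-methoxy-4-[tri(propan-2-yl)silyloxy]phenyl}furan-2-yl]ethan-1-one, via 5-lithiofuran 13 (not isolated)
Conditions: n-BuLi (1.1 equiv), THF, −78 to −30 °C; MeC(O)N(OMe)Me (1.3 equiv), −78 to 0 °C; aq. NH4Cl
Reagents that add atoms: N-methoxy-N-methylacetamide, CC(=O)N(C)OC
Why: α-Lithiation of the furan at C5, its only free α-position and the most acidic C–H bond of 12, followed by acylation with a Weinreb amide, whose chelated tetrahedral adduct prevents over-addition, gives the methyl ketone.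

Step 7
Reactants: 14 1-[4-(1,3-dioxolan-2-yl)-5-{2-methoxy-4-[tri(propan-2-yl)silyloxy]phenyl}furan-2-yl]ethan-1-one
Product: 16 2-diazo-1-[4-(1,3-dioxolan-2-yl)-5-{2-methoxy-4-[tri(propan-2-yl)silyloxy]phenyl}furan-2-yl]ethan-1-one, via trifluoroacetyl ketone 15 (not isolated)
Conditions: LiN(SiMe3)2 (1.1 equiv), THF, −78 °C; CF3CO2CH2CF3 (1.2 equiv); cold 5% aq. citric acid, crude 15 taken on; MsN3 (1.5 equiv), Et3N (1.5 equiv), H2O (1 equiv), MeCN, rt
Reagents that add atoms: methanesulfonyl azide, CS(=O)(=O)N=[N+]=[N-]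
Why: Detrifluoroacetylative diazo transfer, in which Claisen trifluoroacetylation of the kinetic lithium enolate activates the methyl ketone as 1,3-diketone 15 and Regitz-type transfer from the sulfonyl azide with loss of the trifluoroacetyl group gives the diazomethyl ketone under conditions that leave acetal and silyl ether untouched.

Step 8
Reactants: 16 2-diazo-1-[4-(1,3-dioxolan-2-yl)-5-{2-methoxy-4-[tri(propan-2-yl)silyloxy]phenyl}furan-2-yl]ethan-1-one; 5 triethyl[(6-methoxy-2-methylhex-5-yn-2-yl)oxy]silane
Product: 21 3-(1,3-dioxolan-2-yl)-6-methoxy-2-{2-methoxy-4-[tri(propan-2-yl)silyloxy]phenyl}-5-{3-methyl-3-[(triethylsilyl)oxy]butyl}-1-benzofuran-4-ol, via furylketene 17 (not isolated), via 4-furylcyclobutenone 18 (not isolated), via dienylketene 19 (not isolated), via 3aH-benzofuranone 20 (not isolated)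
Conditions: 16 (1.0 equiv), 5 (1.5 equiv), degassed ClCH2CH2Cl (0.1 M), base-washed Pyrex, hν (medium-pressure Hg lamp), rt until 16 is consumed; then 80 °C in the dark
Reagents that add atoms: none
Why: Irradiation expels N2 from 16 and the furyl group shifts to the carbene carbon (Wolff rearrangement, new C7–C7a bond) to give furylketene 17, whose carbonyl carbon is attacked by the nucleophilic, alkyl-bearing carbon of ynol ether 5, so that the [2+2] cycloaddition can give only the 2-alkyl-3-methoxycyclobutenone 18 (bonds C4–C5 and C6–C7). Reversible 4π electrocyclic opening of 18 (thermal or photochemical) gives dienylketene 19, and the isomer with the furyl group cis to the ketene carbon closes ring A by a thermal disrotatory 6π electrocyclisation of the ketene carbon onto furan C3 (bond C3a–C4), the weak aromaticity of furan making the dearomatised dienone 20 cheap to reach, after which enolisation of 20 gives the phenol. The closest known reaction is the aromatic annulation of aryl and heteroaryl α-diazo ketones with alkoxy- and silyloxyalkynes (second-generation Danheiser benzannulation). The only ring closed is the six-membered carbocycle, by 6π electrocyclisation; the stereocentres of 18 (ring carbon bearing the furyl group) and 20 (C3a) form racemic and are erased on aromatisation, so no stereocontrol is needed. The step needs regiocontrol in the cycloaddition, secured by the ketene/ynol ether polarity (OH at C4, chain at C5, OMe at C6, H at C7), and a single site of closure, secured because C3 is the only carbon next to the ketene-bearing C2 of the furan. Interception of the ketenes by hydroxyl groups is excluded by the two silyl ethers (a free side-chain hydroxyl would lactonise 19), the dioxolane keeps the formyl group away from carbene, ketene and ynol ether, and the methyl ynol ether has no path for retro-ene fragmentation on heating.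

Step 9
Reactants: 21 3-(1,3-dioxolan-2-yl)-6-methoxy-2-{2-methoxy-4-[tri(propan-2-yl)silyloxy]phenyl}-5-{3-methyl-3-[(triethylsilyl)oxy]butyl}-1-benzofuran-4-ol
Product: 23 Ebenfuran VI (4-hydroxy-2-(4-hydroxy-2-methoxyphenyl)-5-(3-hydroxy-3-methylbutyl)-6-methoxy-1-benzofuran-3-carbaldehyde), via desilylated acetal 22 (not isolated)
Conditions: Bu4NF (3 equiv), degassed THF, 0 °C to rt; then 1 M aq. HCl to pH 1, rt, short reaction time
Reagents that add atoms: water, O
Why: Fluoride-induced desilylation cleaves the aryl and the tertiary silyl ether to 22, and acid-catalysed acetal hydrolysis then unveils the formyl group quickly because the oxocarbenium ion at C3 is stabilised by O1 and the 2-aryl group, while dilute aqueous acid at room temperature should not ionise the tertiary alcohol, so cyclisation to a chromane with the 4-OH is not expected.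

**Compound list**

1 | 4-bromo-2-methylbutan-2-ol | CC(C)(O)CCBr | starting material
2 | [(4-bromo-2-methylbutan-2-yl)oxy]triethylsilane | CC[Si](CC)(CC)OC(C)(C)CCBr | intermediate
3 | 2-chloro-1,1-dimethoxyethane | COC(CCl)OC | starting material
4 | sodium methoxyacetylide (sodium 2-methoxyethynide) | COC#[C-].[Na+] | intermediate
5 | triethyl[(6-methoxy-2-methylhex-5-yn-2-yl)oxy]silane | COC#CCCC(C)(C)O[Si](CC)(CC)CC | intermediate
6 | 4-bromo-3-methoxyphenol | COc1cc(O)ccc1Br | starting material
7 | (4-bromo-3-methoxyphenoxy)tri(propan-2-yl)silane | COc1cc(O[Si](C(C)C)(C(C)C)C(C)C)ccc1Br | intermediate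
8 | furan-3-carbaldehyde | O=Cc1ccoc1 | starting material
9 | 2-(furan-3-yl)-1,3-dioxolane | C1COC(O1)c1ccoc1 | intermediate
10 | [3-(1,3-dioxolan-2-yl)furan-2-yl]lithium | [Li]c1occc1C1OCCO1 | intermediate
11 | chloro[3-(1,3-dioxolan-2-yl)furan-2-yl]zinc | Cl[Zn]c1occc1C1OCCO1 | intermediate
12 | {4-[3-(1,3-dioxolan-2-yl)furan-2-yl]-3-methoxyphenoxy}tri(propan-2-yl)silane | COc1cc(O[Si](C(C)C)(C(C)C)C(C)C)ccc1-c1occc1C1OCCO1 | intermediate
13 | [4-(1,3-dioxolan-2-yl)-5-{2-methoxy-4-[tri(propan-2-yl)silyloxy]phenyl}furan-2-yl]lithium | COc1cc(O[Si](C(C)C)(C(C)C)C(C)C)ccc1-c1oc([Li])cc1C1OCCO1 | intermediate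
14 | 1-[4-(1,3-dioxolan-2-yl)-5-{2-methoxy-4-[tri(propan-2-yl)silyloxy]phenyl}furan-2-yl]ethan-1-one | COc1cc(O[Si](C(C)C)(C(C)C)C(C)C)ccc1-c1oc(C(C)=O)cc1C1OCCO1 | intermediate
15 | 1-[4-(1,3-dioxolan-2-yl)-5-{2-methoxy-4-[tri(propan-2-yl)silyloxy]phenyl}furan-2-yl]-4,4,4-trifluorobutane-1,3-dione | COc1cc(O[Si](C(C)C)(C(C)C)C(C)C)ccc1-c1oc(C(=O)CC(=O)C(F)(F)F)cc1C1OCCO1 | intermediate
16 | 2-diazo-1-[4-(1,3-dioxolan-2-yl)-5-{2-methoxy-4-[tri(propan-2-yl)silyloxy]phenyl}furan-2-yl]ethan-1-one | COc1cc(O[Si](C(C)C)(C(C)C)C(C)C)ccc1-c1oc(C(=O)C=[N+]=[N-])cc1C1OCCO1 | intermediate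
17 | 2-[4-(1,3-dioxolan-2-yl)-5-{2-methoxy-4-[tri(propan-2-yl)silyloxy]phenyl}furan-2-yl]ethen-1-one (furylketene) | COc1cc(O[Si](C(C)C)(C(C)C)C(C)C)ccc1-c1oc(C=C=O)cc1C1OCCO1 | intermediate
18 | rac-4-[4-(1,3-dioxolan-2-yl)-5-{2-methoxy-4-[tri(propan-2-yl)silyloxy]phenyl}furan-2-yl]-3-methoxy-2-{3-methyl-3-[(triethylsilyl)oxy]butyl}cyclobut-2-en-1-one | COC1=C(CCC(C)(C)O[Si](CC)(CC)CC)C(=O)C1c1cc(C2OCCO2)c(-c2ccc(O[Si](C(C)C)(C(C)C)C(C)C)cc2OC)o1 | intermediate
19 | (3E)-4-[4-(1,3-dioxolan-2-yl)-5-{2-methoxy-4-[tri(propan-2-yl)silyloxy]phenyl}furan-2-yl]-3-methoxy-2-{3-methyl-3-[(triethylsilyl)oxy]butyl}buta-1,3-dien-1-one (dienylketene, furyl cis to the ketene carbon) | O=C=C(CCC(C)(C)O[Si](CC)(CC)CC)/C(OC)=C\c1cc(C2OCCO2)c(-c2ccc(O[Si](C(C)C)(C(C)C)C(C)C)cc2OC)o1 | intermediate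
20 | rac-3-(1,3-dioxolan-2-yl)-6-methoxy-2-{2-methoxy-4-[tri(propan-2-yl)silyloxy]phenyl}-5-{3-methyl-3-[(triethylsilyl)oxy]butyl}-1-benzofuran-4(3aH)-one | O=C1C(CCC(C)(C)O[Si](CC)(CC)CC)=C(OC)C=C2OC(-c3ccc(O[Si](C(C)C)(C(C)C)C(C)C)cc3OC)=C(C3OCCO3)C12 | intermediate
21 | 3-(1,3-dioxolan-2-yl)-6-methoxy-2-{2-methoxy-4-[tri(propan-2-yl)silyloxy]phenyl}-5-{3-methyl-3-[(triethylsilyl)oxy]butyl}-1-benzofuran-4-ol | COc1cc(O[Si](C(C)C)(C(C)C)C(C)C)ccc1-c1oc2cc(OC)c(CCC(C)(C)O[Si](CC)(CC)CC)c(O)c2c1C1OCCO1 | intermediate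
22 | 3-(1,3-dioxolan-2-yl)-2-(4-hydroxy-2-methoxyphenyl)-5-(3-hydroxy-3-methylbutyl)-6-methoxy-1-benzofuran-4-ol | COc1cc(O)ccc1-c1oc2cc(OC)c(CCC(C)(C)O)c(O)c2c1C1OCCO1 | intermediate
23 | Ebenfuran VI, 4-hydroxy-2-(4-hydroxy-2-methoxyphenyl)-5-(3-hydroxy-3-methylbutyl)-6-methoxy-1-benzofuran-3-carbaldehyde | COc1cc(O)ccc1-c1oc2cc(OC)c(CCC(C)(C)O)c(O)c2c1C=O | target

Total step count: 9. Longest linear sequence: 6 steps (steps 4, 5, 6, 7, 8, 9).

Steps most likely to fail:

Step 8. The photochemical stage may suffer from competing light absorption by the arylfuran chromophore and by the product, from trapping of the carbene by the ynol ether before the 1,2-shift, and from acylation of the product phenol by ketene 17. As a fallback the ketene would be generated in the dark. Setting out from 16, silver-catalysed Wolff rearrangement in water (PhCO2Ag, Et3N, dioxane–H2O) would give [4-(1,3-dioxolan-2-yl)-5-{2-methoxy-4-[tri(propan-2-yl)silyloxy]phenyl}furan-2-yl]acetic acid F1. 1-Chloro-N,N,2-trimethylprop-1-en-1-amine would convert it under neutral conditions into [4-(1,3-dioxolan-2-yl)-5-{2-methoxy-4-[tri(propan-2-yl)silyloxy]phenyl}furan-2-yl]acetyl chloride F2. Slow addition of Et3N to F2 and 5 in toluene at 80–110 °C would form ketene 17 by dehydrochlorination and carry it through 18, 19 and 20 to 21, where the route is rejoined.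

Step 2. E2 elimination of the bromide by amide or acetylide, poor solubility of the lipophilic bromide in ammonia and partial desilylation may erode the alkylation. As a fallback the triple bond would be made by elimination instead of alkylation. Setting out from 2, Mg in THF would give {3-methyl-3-[(triethylsilyl)oxy]butyl}magnesium bromide F3, which with N,2-dimethoxy-N-methylacetamide would give 1-methoxy-5-methyl-5-[(triethylsilyl)oxy]hexan-2-one F4. LiN(SiMe3)2 and PhNTf2 (THF, −78 °C) should deprotonate the more acidic methoxy-bearing carbon and give (1Z)-1-methoxy-5-methyl-5-[(triethylsilyl)oxy]hex-1-en-2-yl trifluoromethanesulfonate F5. KOtBu would then eliminate triflate anti to the vinylic hydrogen and give ynol ether 5, where the route is rejoined.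

Step 5. Metalation may go partly to C5 of the furan, and slow oxidative addition to the hindered, electron-rich bromide may favour homocoupling and protonation of the organozinc. As a fallback the regiochemistry would be bought with the starting material. Setting out from 7, Suzuki–Miyaura coupling with commercial (3-formylfuran-2-yl)boronic acid (Pd(OAc)2, SPhos, K3PO4, THF–H2O, 40 °C) would give 2-{2-methoxy-4-[tri(propan-2-yl)silyloxy]phenyl}furan-3-carbaldehyde F6, and acetalisation under the conditions of step 4 would return to 12.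

**Further compounds**

F1 | step 8 | [4-(1,3-dioxolan-2-yl)-5-{2-methoxy-4-[tri(propan-2-yl)silyloxy]phenyl}furan-2-yl]acetic acid | COc1cc(O[Si](C(C)C)(C(C)C)C(C)C)ccc1-c1oc(CC(O)=O)cc1C1OCCO1
F2 | step 8 | [4-(1,3-dioxolan-2-yl)-5-{2-methoxy-4-[tri(propan-2-yl)silyloxy]phenyl}furan-2-yl]acetyl chloride | COc1cc(O[Si](C(C)C)(C(C)C)C(C)C)ccc1-c1oc(CC(Cl)=O)cc1C1OCCO1
F3 | step 2 | {3-methyl-3-[(triethylsilyl)oxy]butyl}magnesium bromide | CC[Si](CC)(CC)OC(C)(C)CC[Mg]Br
F4 | step 2 | 1-methoxy-5-methyl-5-[(triethylsilyl)oxy]hexan-2-one | COCC(=O)CCC(C)(C)O[Si](CC)(CC)CC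
F5 | step 2 | (1Z)-1-methoxy-5-methyl-5-[(triethylsilyl)oxy]hex-1-en-2-yl trifluoromethanesulfonate | CO/C=C(\OS(=O)(=O)C(F)(F)F)CCC(C)(C)O[Si](CC)(CC)CC
F6 | step 5 | 2-{2-methoxy-4-[tri(propan-2-yl)silyloxy]phenyl}furan-3-carbaldehyde | COc1cc(O[Si](C(C)C)(C(C)C)C(C)C)ccc1-c1occc1C=O
A1 | direct plan | 2-(benzyloxy)-3-iodo-4-methoxy-6-(methoxymethoxy)benzaldehyde | O=Cc1c(OCc2ccccc2)c(I)c(OC)cc1OCOC
A2 | direct plan | (E)-1-[4-(benzyloxy)-2-methoxyphenyl]-3-[2-(benzyloxy)-3-iodo-4-methoxy-6-(methoxymethoxy)phenyl]prop-2-en-1-one | COc1cc(OCc2ccccc2)ccc1C(=O)/C=C/c1c(OCc2ccccc2)c(I)c(OC)cc1OCOC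
A3 | direct plan | 4-(benzyloxy)-2-[4-(benzyloxy)-2-methoxyphenyl]-5-iodo-6-methoxy-1-benzofuran-3-carbaldehyde | COc1cc(OCc2ccccc2)ccc1-c1oc2cc(OC)c(I)c(OCc3ccccc3)c2c1C=O
A4 | direct plan | 4-(benzyloxy)-2-[4-(benzyloxy)-2-methoxyphenyl]-5-(3-hydroxy-3-methylbut-1-yn-1-yl)-6-methoxy-1-benzofuran-3-carbaldehyde | COc1cc(OCc2ccccc2)ccc1-c1oc2cc(OC)c(C#CC(C)(C)O)c(OCc3ccccc3)c2c1C=O
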